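Ring A is annulated last onto a ring B that comes from (R)-carvone. The key step exploits the gem-dimethyl carbon C4 and the C1–C3 chain of ring A: C2–C3 arrive as acrolein, C4 is the isopropenyl carbon on C5, and C1 is a formyl carbon on quaternary C10, so the precursor is monocyclic 6-formyl-6-methylcarvone. One iron-hydride-initiated operation joins C4 to C3 by radical conjugate addition and C2 to C1 by aldol closure, giving the trans-decalin; the extra C1 hydroxyl and C2 formyl groups are then excised to reach drimenol. Markovnikov hydration, aldol condensation with a cyclopentane-1,2-dione enol ether, allylic oxidation, reagent-controlled reduction and chloride inversion complete the chlorinated ring.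

Key step: step 4

Remark: drimane numbering is used for the decalin (C11 is the exocyclic CH); the five-membered ring is numbered C1'–C5' as in 2-methoxycyclopent-2-en-1-one 22 (C1' carbonyl carbon, C2' methoxy-bearing carbon, C5' the carbon that becomes the alkylidene carbon). The target is taken as one enol tautomer of a 4-alkylidene-5-chlorocyclopentane-1,3-dione; the route delivers the dione, which should settle as the drawn conjugated enol.

Step 1
Reactants: 1 (R)-(−)-carvone
Product: 3 (5R,6S)-2,6-dimethyl-5-(prop-1-en-2-yl)cyclohex-2-en-1-one (trans-6-methylcarvone), via lithium enolate 2 (not isolated)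
Conditions: LDA, THF, −78 °C; then MeI, −78 to 0 °C
Reagents that add atoms: iodomethane CI
Why: Kinetic α'-deprotonation of the enone at C6 and SN2 methylation of the lithium enolate (enolate alkylation) should give mainly the trans isomer; the new centre is planarised again in step 2, so its configuration does not matter.

Step 2
Reactants: 3 trans-6-methylcarvone
Product: 5 (5S,6R)-6-(hydroxymethyl)-2,6-dimethyl-5-(prop-1-en-2-yl)cyclohex-2-en-1-one, via lithium enolate 4 (not isolated)
Conditions: LDA, THF, −78 °C; then CH2O (gas), −78 °C; aq. NH4Cl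
Reagents that add atoms: formaldehyde C=O
Why: Aldol hydroxymethylation of the regiodefined tetrasubstituted enolate; formaldehyde should enter anti to the pseudoaxial isopropenyl group, which sets the quaternary centre (future C10) with the methyl cis and the CH2OH trans to the isopropenyl group.

Step 3
Reactants: 5 hydroxymethyl ketone
Product: 6 (1R,6S)-1,3-dimethyl-2-oxo-6-(prop-1-en-2-yl)cyclohex-3-ene-1-carbaldehyde
Conditions: Dess–Martin periodinane, CH2Cl2, 0 °C to rt
Reagents that add atoms: none
Why: Dess–Martin oxidation of the neopentyl primary alcohol under non-basic conditions should avoid retro-aldol loss of formaldehyde and deformylation of the non-enolisable β-keto aldehyde; no stereocentre is touched.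

Step 4
Reactants: 6 keto aldehyde; 7 acrolein
Product: 10 2-formyl-1-hydroxy-11-nordrim-7-en-9-one (trans-fused; C1/C2 epimer mixture), via tertiary alkyl radical 8 (not isolated), via iron enolate 9 (not isolated)
Conditions: Fe(acac)3, PhSiH3, acrolein (excess), EtOH/ethylene glycol, 0 °C to rt
Reagents that add atoms: none
Why: The iron hydride formed from Fe(acac)3 and PhSiH3 transfers a hydrogen atom to the terminal CH2 of the isopropenyl group, and the tertiary C4 radical 8 adds to the β-carbon of acrolein (C3–C4 bond, gem-dimethyl quaternary centre); reduction of the α-formyl radical gives iron enolate 9, whose C2 attacks the C1 formyl group (C1–C2 bond). The closest known reaction type is the hydrogen-atom-transfer-initiated radical–polar crossover annulation (Giese addition, then aldol) of γ,δ-unsaturated aldehydes with enals, and 6 is exactly such an α-quaternary γ,δ-unsaturated aldehyde. Ring A closes in a 6-(enolexo)-exo-trig aldol after the intermolecular radical addition. The C1 carbinol and C2 formyl centres need no control, since both are erased in steps 5 and 6, while the trans ring fusion (H-5 α, CH3-10 β) follows from the trans arrangement of formyl and isopropenyl groups set in step 2, both equatorial in the cyclising chair. The step needs hydrogen-atom transfer to the electron-neutral 1,1-disubstituted alkene and not to the electron-poor enone, capture of the nucleophilic radical by excess acrolein, and aldol at the formyl group instead of the conjugated C9 ketone. These should follow from the polarity match of the hydridic iron hydride and of the nucleophilic tertiary radical, and from the far higher electrophilicity of the aldehyde compared with the conjugated C9 ketone, which is flanked by the quaternary carbon and whose attack would build a more congested bicyclo[3.3.1]nonane.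

Step 5
Reactants: 10 hydroxy aldehyde
Product: 12 2-formyl-11-nordrima-1,7-dien-9-one, via mesylate 11 (not isolated)
Conditions: MsCl, Et3N (excess), CH2Cl2, 0 °C to rt
Reagents that add atoms: none
Why: Mesylation of the C1 alcohol and E1cB elimination through the aldehyde enolate (aldol-type dehydration) should give the conjugated enal and erase the C1 and C2 stereocentres.

Step 6
Reactants: 12 enal
Product: 13 11-nordrima-1,7-dien-9-one
Conditions: RhCl(PPh3)3 (1 equiv), toluene, 110 °C
Reagents that add atoms: none
Why: Tsuji–Wilkinson decarbonylation (oxidative addition into the formyl C–H bond, CO extrusion, reductive elimination) should leave the C1=C2 alkene in place and touch no stereocentre.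

Step 7
Reactants: 13 dienone
Product: 14 11-nordrim-7-en-9-one [(4aS,8aS)-2,5,5,8a-tetramethyl-4a,5,6,7,8,8a-hexahydronaphthalen-1(4H)-one]
Conditions: H2 (1 atm), RhCl(PPh3)3 (cat.), benzene, rt
Reagents that add atoms: none
Why: Homogeneous hydrogenation with RhCl(PPh3)3 should reduce the cis-disubstituted C1=C2 alkene and leave the trisubstituted conjugated C7=C8 enone untouched; no new stereocentre is formed.

Step 8
Reactants: 14 bicyclic enone
Product: 15 drima-7,9(11)-diene
Conditions: Ph3PCH3Br, KOtBu, toluene, 100 °C
Reagents that add atoms: methyltriphenylphosphonium bromide C[P+](c1ccccc1)(c1ccccc1)c1ccccc1.[Br-]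
Why: Wittig methylenation of the hindered C9 ketone under forcing conditions, as used for 2,6,6-trisubstituted cyclohexenones, should give the exocyclic 1,3-diene; no stereocentre is formed.

Step 9
Reactants: 15 diene
Product: 17 (−)-drimenol (drim-7-en-11-ol), via alkylborane 16 (not isolated)
Conditions: 9-BBN, THF, 0 °C to rt; then NaOH, H2O2, 0 °C
Reagents that add atoms: hydrogen peroxide OO
Why: Hydroboration–oxidation: 9-BBN should add anti-Markovnikov to the exocyclic C9=C11 bond from the α face, opposite the axial C10 methyl group, so H-9 becomes α and the CH2OH group β (equatorial).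

Step 10
Reactants: 17 drimenol
Product: 19 drimane-8β,11-diol (8-epi; 8α-CH3), via organomercurial 18 (not isolated)
Conditions: Hg(OAc)2, THF/H2O, rt; then NaBH4, aq. NaOH, 0 °C
Reagents that add atoms: water O
Why: Oxymercuration–demercuration (Markovnikov hydration): the mercurinium ion should form on the less hindered α face and be opened trans-diaxially by water at tertiary C8 from the β face, which sets the axial 8β-hydroxyl and equatorial 8α-methyl groups before NaBH4 replaces mercury at C7 by hydrogen.

Step 11
Reactants: 19 diol
Product: 20 8β-hydroxydriman-11-al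
Conditions: TEMPO (cat.), PhI(OAc)2, CH2Cl2, rt
Reagents that add atoms: none
Why: The oxoammonium (TEMPO) oxidation is selective for the primary alcohol and stops at the aldehyde under neutral conditions, so the tertiary alcohol and the C9 centre (formyl already equatorial) should be unaffected.

Step 12
Reactants: 21 cyclopentane-1,2-dione
Product: 22 2-methoxycyclopent-2-en-1-one
Conditions: MeOH, TsOH (cat.), benzene, reflux (water removed)
Reagents that add atoms: methanol CO
Why: Acid-catalysed O-methylation of the enol form of the 1,2-dione (diosphenol ether formation) driven by removal of water.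

Step 13
Reactants: 22 2-methoxycyclopent-2-en-1-one; 20 hydroxy aldehyde
Product: 24 5-(8β,11-dihydroxydriman-11-yl)-2-methoxycyclopent-2-en-1-one (epimer mixture at C11 and C5'), via lithium enolate 23 (not isolated)
Conditions: LDA, THF, −78 °C (22 in excess); then 20, −78 °C; AcOH quench
Reagents that add atoms: none
Why: Kinetic α'-deprotonation of the enone and aldol addition of the cross-conjugated lithium enolate to the hindered aldehyde; the tertiary alcohol should not be deprotonated by a ketone enolate at −78 °C (no retro-aldol), and both new centres disappear in step 14.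

Step 14
Reactants: 24 aldol adduct
Product: 26 (E)-5-(8β-hydroxydriman-11-ylidene)-2-methoxycyclopent-2-en-1-one, via mesylate 25 (not isolated)
Conditions: MsCl, Et3N, CH2Cl2, 0 °C; then DBU, rt
Reagents that add atoms: none
Why: Mesylation of the secondary aldol hydroxyl and E1cB elimination (aldol condensation) should give the thermodynamically preferred (E)-alkylidene ketone, with the drimanyl group anti to the C1' carbonyl and therefore cis to C4', the carbon that carries the enol oxygen in the target; the hindered axial tertiary alcohol is not sulfonylated.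

Step 15
Reactants: 26 dienone
Product: 27 (E)-5-(8β-hydroxydriman-11-ylidene)-2-methoxycyclopent-2-ene-1,4-dione
Conditions: Rh2(cap)4 (cap = caprolactamate, cat.), t-BuOOH, K2CO3 (cat.), CH2Cl2, rt
Reagents that add atoms: tert-butyl hydroperoxide CC(C)(C)OO
Why: Allylic C–H oxidation by the tert-butylperoxyl radical should take the doubly allylic C4' methylene, the weakest C–H bond, through a mixed peroxide to the ketone (enone to ene-dione); the alkene geometry set in step 14 is untouched.

Step 16
Reactants: 27 ene-dione
Product: 28 (4S,5Z)-4-hydroxy-5-(8β-hydroxydriman-11-ylidene)-3-methoxycyclopent-2-en-1-one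
Conditions: Me-CBS oxazaborolidine (0.3 equiv, enantiomer that gives the drawn configuration), catecholborane, toluene, −78 °C; then MeOH, pH 7 buffer
Reagents that add atoms: none
Why: Corey–Bakshi–Shibata reduction: the C1' carbonyl, not deactivated by the vinylogous-ester conjugation that tames C4'=O, should be reduced 1,2, and the catalyst of the appropriate hand, reading the methoxy-substituted endocyclic flank as the large group, should deliver hydride to the face that gives the (S)-carbinol (reagent control, remote from the terpenoid centres).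

Step 17
Reactants: 28 (S)-carbinol
Product: 29 (4R,5E)-4-chloro-5-(8β-hydroxydriman-11-ylidene)-3-methoxycyclopent-2-en-1-one
Conditions: PPh3, Cl3CC(O)CCl3, CH2Cl2, −20 °C
Reagents that add atoms: hexachloroacetone ClC(Cl)(Cl)C(=O)C(Cl)(Cl)Cl
Why: Appel-type chlorination: chloride should displace the alkoxyphosphonium group by SN2 with inversion to give the (R)-chloride, because ionisation would give an antiaromatic cyclopentadienyl-type cation, SN2' attack at C11 would give a cyclopentadienone, and SN2' attack at the other allylic terminus would be on the electron-rich α-carbon of the vinylogous ester; the hindered tertiary alcohol does not react at low temperature.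

Step 18
Reactants: 29 chloro vinylogous ester
Product: 30 (4E,5R)-5-chloro-3-hydroxy-4-[(5S,8S,9R,10S)-8-hydroxydriman-11-ylidene]cyclopent-2-en-1-one (CNP0279879.2)
Conditions: 1 M HCl (aq), THF, rt
Reagents that add atoms: water O
Why: Acid hydrolysis of the vinylogous methyl ester (addition of water at C2', loss of methanol) should release the 1,3-dione as the drawn conjugated enol; dilute aqueous acid leaves the C1' chloride, the tertiary alcohol and all stereocentres untouched, whereas base is avoided because the C1' hydrogen of 29 is acidic.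

Compound list
1 | (R)-(−)-carvone, (5R)-2-methyl-5-(prop-1-en-2-yl)cyclohex-2-en-1-one | CC1=CC[C@H](CC1=O)C(C)=C | starting material
2 | lithium enolate of 1 (C6 deprotonated) | CC1=CC[C@H](C=C1[O-])C(C)=C.[Li+] | intermediate
3 | (5R,6S)-2,6-dimethyl-5-(prop-1-en-2-yl)cyclohex-2-en-1-one (trans-6-methylcarvone) | C[C@@H]1C(=O)C(C)=CC[C@H]1C(C)=C | intermediate
4 | lithium enolate of 3 | CC1=CC[C@H](C(C)=C1[O-])C(C)=C.[Li+] | intermediate
5 | (5S,6R)-6-(hydroxymethyl)-2,6-dimethyl-5-(prop-1-en-2-yl)cyclohex-2-en-1-one | OC[C@]1(C)C(=O)C(C)=CC[C@H]1C(C)=C | intermediate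
6 | (1R,6S)-1,3-dimethyl-2-oxo-6-(prop-1-en-2-yl)cyclohex-3-ene-1-carbaldehyde | O=C[C@]1(C)C(=O)C(C)=CC[C@H]1C(C)=C | intermediate
7 | acrolein (prop-2-enal) | C=CC=O | starting material
8 | tertiary C4 radical from hydrogen-atom transfer to 6 | O=C[C@]1(C)C(=O)C(C)=CC[C@H]1[C](C)C | intermediate
9 | iron enolate of the Giese adduct (drawn as the enolate anion) | O=C[C@]1(C)C(=O)C(C)=CC[C@H]1C(C)(C)CC=C[O-] | intermediate
10 | 2-formyl-1-hydroxy-11-nordrim-7-en-9-one (H-5 α, CH3-10 β; C1/C2 epimer mixture) | CC1(C)CC(C=O)C(O)[C@]2(C)C(=O)C(C)=CC[C@@H]12 | intermediate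
11 | C1 mesylate of 10 | CC1(C)CC(C=O)C(OS(C)(=O)=O)[C@]2(C)C(=O)C(C)=CC[C@@H]12 | intermediate
12 | 2-formyl-11-nordrima-1,7-dien-9-one | CC1(C)CC(C=O)=C[C@]2(C)C(=O)C(C)=CC[C@@H]12 | intermediate
13 | 11-nordrima-1,7-dien-9-one | CC1(C)CC=C[C@]2(C)C(=O)C(C)=CC[C@@H]12 | intermediate
14 | 11-nordrim-7-en-9-one, (4aS,8aS)-2,5,5,8a-tetramethyl-4a,5,6,7,8,8a-hexahydronaphthalen-1(4H)-one | CC1(C)CCC[C@]2(C)C(=O)C(C)=CC[C@@H]12 | intermediate
15 | drima-7,9(11)-diene | CC1(C)CCC[C@]2(C)C(=C)C(C)=CC[C@@H]12 | intermediate
16 | B-(drim-7-en-11-yl)-9-borabicyclo[3.3.1]nonane | CC1(C)CCC[C@]2(C)[C@@H](CB3C4CCCC3CCC4)C(C)=CC[C@@H]12 | intermediate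
17 | (−)-drimenol, drim-7-en-11-ol (9β-CH2OH) | CC1(C)CCC[C@]2(C)[C@@H](CO)C(C)=CC[C@@H]12 | intermediate
18 | 7α-(acetoxymercurio)drimane-8β,11-diol | CC1(C)CCC[C@]2(C)[C@@H](CO)[C@@](C)(O)[C@H]([Hg]OC(C)=O)C[C@@H]12 | intermediate
19 | drimane-8β,11-diol (8-epi; 8α-CH3) | CC1(C)CCC[C@]2(C)[C@@H](CO)[C@@](C)(O)CC[C@@H]12 | intermediate
20 | 8β-hydroxydriman-11-al | CC1(C)CCC[C@]2(C)[C@@H](C=O)[C@@](C)(O)CC[C@@H]12 | intermediate
21 | cyclopentane-1,2-dione | O=C1CCCC1=O | starting material
22 | 2-methoxycyclopent-2-en-1-one | COC1=CCCC1=O | intermediate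
23 | lithium enolate of 22 (C5' deprotonated) | COC1=CCC=C1[O-].[Li+] | intermediate
24 | 5-(8β,11-dihydroxydriman-11-yl)-2-methoxycyclopent-2-en-1-one (epimer mixture at C11 and C5') | CC1(C)CCC[C@]2(C)[C@@H](C(O)C3CC=C(OC)C3=O)[C@@](C)(O)CC[C@@H]12 | intermediate
25 | C11 mesylate of 24 | CC1(C)CCC[C@]2(C)[C@@H](C(OS(C)(=O)=O)C3CC=C(OC)C3=O)[C@@](C)(O)CC[C@@H]12 | intermediate
26 | (E)-5-(8β-hydroxydriman-11-ylidene)-2-methoxycyclopent-2-en-1-one | CC1(C)CCC[C@]2(C)[C@@H](/C=C3\CC=C(OC)C3=O)[C@@](C)(O)CC[C@@H]12 | intermediate
27 | (E)-5-(8β-hydroxydriman-11-ylidene)-2-methoxycyclopent-2-ene-1,4-dione | CC1(C)CCC[C@]2(C)[C@@H](/C=C3\C(=O)C=C(OC)C3=O)[C@@](C)(O)CC[C@@H]12 | intermediate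
28 | (4S,5Z)-4-hydroxy-5-(8β-hydroxydriman-11-ylidene)-3-methoxycyclopent-2-en-1-one | CC1(C)CCC[C@]2(C)[C@@H](/C=C3\C(=O)C=C(OC)[C@H]3O)[C@@](C)(O)CC[C@@H]12 | intermediate
29 | (4R,5E)-4-chloro-5-(8β-hydroxydriman-11-ylidene)-3-methoxycyclopent-2-en-1-one | CC1(C)CCC[C@]2(C)[C@@H](/C=C3\C(=O)C=C(OC)[C@@H]3Cl)[C@@](C)(O)CC[C@@H]12 | intermediate
30 | (4E,5R)-5-chloro-3-hydroxy-4-[(5S,8S,9R,10S)-8-hydroxydriman-11-ylidene]cyclopent-2-en-1-one | CC1(C)CCC[C@]2(C)[C@@H](/C=C3\C(O)=CC(=O)[C@@H]3Cl)[C@@](C)(O)CC[C@@H]12 | target

Total step count: 18
Longest linear sequence: 17 steps (steps 1–11 and 13–18, from (R)-carvone); step 12 is a one-step side branch.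

Three steps most likely to fail, each with its fallback:

First, the oxazaborolidine reduction of step 16. Facial discrimination may be poor, because both flanks of the C1' carbonyl are sp2 carbons, so hydride could be delivered to both faces. The fallback sets out from 27. A Luche reduction (NaBH4, CeCl3, MeOH, −78 °C) should reduce C1' regioselectively without facial control, and the two carbinols, being diastereomers, are separated by chromatography. One is 28; the other, (4R,5Z)-4-hydroxy-5-(8β-hydroxydriman-11-ylidene)-3-methoxycyclopent-2-en-1-one F1, is inverted by a Mitsunobu reaction (4-nitrobenzoic acid, PPh3, DIAD, THF) to (1S,5Z)-5-(8β-hydroxydriman-11-ylidene)-2-methoxy-4-oxocyclopent-2-en-1-yl 4-nitrobenzoate F2. Methanolysis of this ester (K2CO3, MeOH, 0 °C) comes back to the route at 28.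

Second, the allylic oxidation of step 15. The peroxyl radical may abstract hydrogen at other sites (the allylic C9–H), add to the enol ether double bond or over-oxidise, instead of oxidising only the C4' methylene. The fallback sets out from 26. Catalytic SeO2 with t-BuOOH (CH2Cl2, rt) should hydroxylate the same methylene by a closed-shell ene reaction and [2,3]-sigmatropic shift on the C5'=C11 alkene, whose more substituted terminus C5' has C4' as its only hydrogen-bearing allylic carbon. This should give (E)-4-hydroxy-5-(8β-hydroxydriman-11-ylidene)-2-methoxycyclopent-2-en-1-one F3 as a C4' epimer mixture. Dess–Martin oxidation of this secondary alcohol comes back to the route at 27.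

Third, the hydration of step 10. The trans-diaxial course may be lost (water attacking a cation-like C8 from the α face, giving the 8α-alcohol), or mercuration of the hindered alkene may be slow. The fallback sets out from 17. A hydroxyl-directed epoxidation (VO(acac)2, t-BuOOH, CH2Cl2) should deliver oxygen to the β face, syn to the C11 hydroxyl, and give 7β,8β-epoxydriman-11-ol F4. LiAlH4 (THF, reflux) should then open the epoxide trans-diaxially at the less substituted C7 from the α face, keeping the C8–O bond, and comes back to the route at 19.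

Further compounds
F1 | step 16 | (4R,5Z)-4-hydroxy-5-(8β-hydroxydriman-11-ylidene)-3-methoxycyclopent-2-en-1-one | CC1(C)CCC[C@]2(C)[C@@H](/C=C3\C(=O)C=C(OC)[C@@H]3O)[C@@](C)(O)CC[C@@H]12
F2 | step 16 | (1S,5Z)-5-(8β-hydroxydriman-11-ylidene)-2-methoxy-4-oxocyclopent-2-en-1-yl 4-nitrobenzoate | CC1(C)CCC[C@]2(C)[C@@H](/C=C3\C(=O)C=C(OC)[C@H]3OC(=O)c4ccc(cc4)[N+]([O-])=O)[C@@](C)(O)CC[C@@H]12
F3 | step 15 | (E)-4-hydroxy-5-(8β-hydroxydriman-11-ylidene)-2-methoxycyclopent-2-en-1-one (C4' epimer mixture) | CC1(C)CCC[C@]2(C)[C@@H](/C=C3\C(O)C=C(OC)C3=O)[C@@](C)(O)CC[C@@H]12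
F4 | step 10 | 7β,8β-epoxydriman-11-ol | CC1(C)CCC[C@]2(C)[C@@H](CO)[C@@]3(C)O[C@H]3C[C@@H]12
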